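**Retrosynthetic overview**

1. Feature: the ten-membered carbocycle is numbered C1 (ring carbon with the exocyclic CH2), C2, C3, C4 (CO2H), quaternary C5, C6, Z C7=C8, C9=C10 (CO2H on C10). The exocyclic C1=CH2 and the ring C9=C10 bond form a 1,3-diene whose inner carbons C1 and C10 are ring neighbours, which is the mark of an endo-mode ring-closing enyne metathesis of a C1≡C10 ynoate.
2. Disconnection 1 (the only ring, closed in the penultimate step): C9=C10 and C1=CH2 lead back to acyclic ynoate 24 with a terminal Z-diene. Both carboxyls are carried as 4-methoxybenzyl esters, because the C4 ester beside quaternary C5 would not saponify under conditions the trienoate tolerates.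
3. Disconnection 2: the C4–C5 bond with both stereocentres comes from an enantioselective Ireland–Claisen rearrangement of allyl ester 7 (hex-5-ynoic acid plus E allylic alcohol 6).
4. Between these, the three arms are elaborated: vinyl to 3-furyl ketone, silyloxyethyl to Z-diene, alkynylsilane to ynoate.
5. Ring order: the furan is bought in (3-bromofuran); the ten-membered ring is formed in step 14; step 15 frees the two acids.

Key step: step 14

Assumption: the (4R,5R)-diazaborolidine controller is taken to favour the chair that gives (2R,3S)-10. Olefin and enolate geometry alone fix the relative configuration, so a reversed facial sense would be met by the (4S,5S)-controller with nothing else changed.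

**Route**

Step 1
Reactants: 1 hex-5-ynoic acid
Product: 3 6-(trimethylsilyl)hex-5-ynoic acid, via silyl ester 2 (not isolated)
Conditions: n-BuLi (2.1 equiv), THF, −78 to 0 °C; Me3SiCl (2.3 equiv); then 1 M HCl, rt
Reagents that add atoms: chlorotrimethylsilane C[Si](C)(C)Cl
Why: Double deprotonation (carboxylate and acetylide) followed by silylation caps the acidic alkyne C–H for steps 4 to 12, and the silyl ester is hydrolysed on acidic work-up while the C(sp)–Si bond stays.

Step 2
Reactants: 4 tert-butyl(but-3-yn-1-yloxy)dimethylsilane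
Product: 6 (2E)-5-{[tert-butyl(dimethyl)silyl]oxy}-3-methylpent-2-en-1-ol, via alkenylalane 5 (not isolated)
Conditions: AlMe3 (2.5 equiv), Zr(C5H5)2Cl2 (0.25 equiv), CH2Cl2, 0 °C to rt; then (CH2O)n, 0 °C to rt; aq. Rochelle salt
Reagents that add atoms: trimethylaluminium C[Al](C)C; paraformaldehyde (formaldehyde unit) C=O
Why: Zirconium-catalysed methylalumination (Negishi carboalumination) is a syn addition that puts CH3 on the internal carbon, and the alkenylalane adds to formaldehyde with retention, which fixes the E trisubstituted olefin needed in step 4.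

Step 3
Reactants: 3 6-(trimethylsilyl)hex-5-ynoic acid; 6 (2E)-5-{[tert-butyl(dimethyl)silyl]oxy}-3-methylpent-2-en-1-ol
Product: 7 (2E)-5-{[tert-butyl(dimethyl)silyl]oxy}-3-methylpent-2-en-1-yl 6-(trimethylsilyl)hex-5-ynoate
Conditions: DCC, DMAP (cat.), CH2Cl2, 0 °C to rt
Reagents that add atoms: none
Why: Steglich esterification of an unhindered primary allylic alcohol with a simple alkanoic acid.

Step 4
Reactants: 7 allyl ester
Product: 10 (2R,3S)-3-(2-{[tert-butyl(dimethyl)silyl]oxy}ethyl)-3-methyl-2-[4-(trimethylsilyl)but-3-yn-1-yl]pent-4-enoic acid, via boron ketene acetal 8 (not isolated), via acyloxyborane 9 (not isolated)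
Conditions: (4R,5R)-2-bromo-4,5-diphenyl-1,3-bis{[3,5-bis(trifluoromethyl)phenyl]sulfonyl}-1,3,2-diazaborolidine (1.3 equiv, made beforehand from the bis-sulfonamide and BBr3, HBr removed in vacuo), i-Pr2NEt, CH2Cl2, −78 °C; then −20 to 4 °C; aqueous work-up
Reagents that add atoms: none
Why: Enantioselective Ireland–Claisen rearrangement in which soft enolisation gives the Z(O)-boron ketene acetal (butynyl chain cis to O–B) and a chair with the E-olefin substituent CH2CH2OTBS equatorial forms the C4–C5 bond, so that the C4 side chain and the silyloxyethyl arm on quaternary C5 end up syn in the carboxyl-to-vinyl zigzag (relative configuration from the two olefin geometries, absolute configuration from the C2-symmetric diazaborolidine).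

Step 5
Reactants: 10 (2R,3S)-acid
Product: 11 4-methoxybenzyl (2R,3S)-3-(2-{[tert-butyl(dimethyl)silyl]oxy}ethyl)-3-methyl-2-[4-(trimethylsilyl)but-3-yn-1-yl]pent-4-enoate
Conditions: 4-methoxybenzyl chloride, K2CO3, DMF, rt
Reagents that add atoms: 4-methoxybenzyl chloride COc1ccc(CCl)cc1
Why: O-alkylation of the carboxylate (SN2 at the benzylic chloride) is indifferent to the shielding of the carboxyl carbon by quaternary C5 and gives an ester that can later be removed without acyl attack.

Step 6
Reactants: 11 4-methoxybenzyl ester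
Product: 13 4-methoxybenzyl (2R,3R)-3-(2-{[tert-butyl(dimethyl)silyl]oxy}ethyl)-5-hydroxy-3-methyl-2-[4-(trimethylsilyl)but-3-yn-1-yl]pentanoate, via alkylborane 12 (not isolated)
Conditions: 9-BBN (1.5 equiv), THF, 0 °C to rt; then 30% H2O2, aq. NaOAc, 0 °C
Reagents that add atoms: hydrogen peroxide OO
Why: Anti-Markovnikov hydroboration–oxidation with bulky 9-BBN should take the monosubstituted vinyl group in preference to the silyl-capped internal alkyne, and the buffered oxidation limits lactonisation onto the hindered ester (the descriptor at C3 changes by priority only).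

Step 7
Reactants: 13 primary alcohol
Product: 14 4-methoxybenzyl (2R,3S)-3-(2-{[tert-butyl(dimethyl)silyl]oxy}ethyl)-3-methyl-5-oxo-2-[4-(trimethylsilyl)but-3-yn-1-yl]pentanoate
Conditions: Dess–Martin periodinane, NaHCO3, CH2Cl2, 0 °C to rt
Reagents that add atoms: none
Why: Dess–Martin oxidation converts the primary alcohol into the aldehyde under buffered conditions that leave C4–H untouched.

Step 8
Reactants: 14 aldehyde; 15 3-bromofuran
Product: 17 4-methoxybenzyl (2R,3S)-3-(2-{[tert-butyl(dimethyl)silyl]oxy}ethyl)-5-(furan-3-yl)-5-hydroxy-3-methyl-2-[4-(trimethylsilyl)but-3-yn-1-yl]pentanoate (both carbinol epimers), via furan-3-yllithium 16 (not isolated)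
Conditions: 15, n-BuLi, THF, −78 °C; then 14, −78 °C; AcOH quench at −78 °C
Reagents that add atoms: none
Why: Bromine–lithium exchange at −78 °C gives the 3-lithiofuran without isomerisation to the 2-isomer, and its 1,2-addition to the aldehyde outpaces attack on the neopentyl-like ester; the new carbinol centre is removed in step 9.

Step 9
Reactants: 17 furyl carbinol
Product: 18 4-methoxybenzyl (2R,3S)-3-(2-{[tert-butyl(dimethyl)silyl]oxy}ethyl)-5-(furan-3-yl)-3-methyl-5-oxo-2-[4-(trimethylsilyl)but-3-yn-1-yl]pentanoate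
Conditions: Dess–Martin periodinane, NaHCO3, CH2Cl2, rt
Reagents that add atoms: none
Why: Dess–Martin oxidation of the heteroaryl carbinol converges both epimers on the 3-furyl ketone.

Step 10
Reactants: 18 silyl ether
Product: 19 4-methoxybenzyl (2R,3S)-5-(furan-3-yl)-3-(2-hydroxyethyl)-3-methyl-5-oxo-2-[4-(trimethylsilyl)but-3-yn-1-yl]pentanoate
Conditions: HF·pyridine, pyridine, THF, 0 °C to rt
Reagents that add atoms: none
Why: Buffered HF cleaves the primary O–Si bond (silyl ether deprotection) while the C(sp)–SiMe3 bond, the ketone and the benzylic ester are kept.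

Step 11
Reactants: 19 primary alcohol
Product: 20 4-methoxybenzyl (2R,3S)-5-(furan-3-yl)-3-methyl-5-oxo-3-(2-oxoethyl)-2-[4-(trimethylsilyl)but-3-yn-1-yl]pentanoate
Conditions: Dess–Martin periodinane, NaHCO3, CH2Cl2, 0 °C to rt
Reagents that add atoms: none
Why: Dess–Martin oxidation of the open hydroxy ketone (in equilibrium with its cyclic hemiketal) gives the keto aldehyde, which cannot undergo an intramolecular aldol to a ring of reasonable size.

Step 12
Reactants: 20 keto aldehyde
Product: 22 4-methoxybenzyl (2R,3S,5Z)-3-[2-(furan-3-yl)-2-oxoethyl]-3-methyl-2-[4-(trimethylsilyl)but-3-yn-1-yl]octa-5,7-dienoate, via phosphine adduct 21 (not isolated)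
Conditions: allyldiphenylphosphine, t-BuLi, THF, −78 °C; Ti(OiPr)4, −78 °C; then 20, −78 to 0 °C; MeI, 0 °C to rt
Reagents that add atoms: allyldiphenylphosphine C=CCP(c1ccccc1)c1ccccc1
Why: In this Z-selective Horner–Wittig-type diene synthesis the titanated allylphosphine adds through its α-carbon to the aldehyde (not the ketone) with erythro selectivity, and P-methylation triggers syn-elimination of Ph2P(O)CH3 to give the terminal Z-diene (C7=C8 Z).

Step 13
Reactants: 22 alkynylsilane
Product: 24 bis(4-methoxybenzyl) (6R)-6-[(3S,5Z)-1-(furan-3-yl)-3-methyl-1-oxoocta-5,7-dien-3-yl]hept-2-ynedioate, via caesium alkynoate 23 (not isolated)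
Conditions: CsF (dried), CO2 (1 atm), DMSO, rt; then 4-methoxybenzyl chloride, rt
Reagents that add atoms: carbon dioxide O=C=O; 4-methoxybenzyl chloride COc1ccc(CCl)cc1
Why: Fluoride-mediated desilylative carboxylation of the alkynylsilane with CO2 gives the caesium alkynoate, which is O-alkylated in the same flask, so no strong base meets the enolisable ketone or C4–H.

Step 14
Reactants: 24 enyne precursor
Product: 26 bis(4-methoxybenzyl) (4R,5S,7Z,9E)-5-[2-(furan-3-yl)-2-oxoethyl]-5-methyl-1-methylidenecyclodeca-7,9-diene-4,10-dicarboxylate (overview locants), via tetraene 25 (not isolated)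
Conditions: second-generation Grubbs catalyst RuCl2(=CHPh)(PCy3)(H2IMes) (15 mol%, in portions), ethylene (1 atm), toluene (1 mM), 80 °C; then argon sparge, 80 °C
Reagents that add atoms: ethylene C=C
Why: Proposed new method: under ethylene the ruthenium methylidene adds across the C1≡C10 ynoate (cross enyne metathesis) to give the 2,3-disubstituted butadiene 25, and the alkylidene then formed at C9 of the terminal Z-diene closes onto the C10 methylene, so that C9=C10 closes the ring and the CH2 on C1 remains as the exocyclic methylene; the direct path, in which the C9 alkylidene adds to the alkyne with C9–C10 bonding and the C1 vinylcarbene is capped by methylene transfer, gives the same product. The closest known reaction type is macrocyclic ring-closing enyne metathesis in the endo mode under ethylene, which gives 1,3-dienes with both alkyne carbons in the ring for twelve-membered and larger rings, whereas a ten-membered closure onto an ynoate with a dienyl partner is not established. The ring is closed in the endo mode (ten-membered, C1 and C10 both in the ring) and the ring size forces C8 and C1 cis on the new C9=C10 bond; no stereocentre is formed and C4 and C5 are untouched. The step needs endo closure (C9 to C10) over the nine-membered alternative (C9 to C1) and no attack at the internal C7=C8 alkene. The first rests on reversibility under ethylene, which should funnel material to the less strained ten-membered ring with the linearly conjugated trienoate, and on avoiding a ruthenium carbene on ester-bearing C10; the second rests on shielding of the Z C7=C8 bond by the neopentyl C6–C5 unit. High dilution suppresses dimerisation.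

Step 15
Reactants: 26 bis(4-methoxybenzyl) ester
Product: 27 (4R,5S,7Z,9E)-5-[2-(furan-3-yl)-2-oxoethyl]-5-methyl-1-methylidenecyclodeca-7,9-diene-4,10-dicarboxylic acid (overview locants; the target)
Conditions: CF3CO2H, anisole, CH2Cl2, 0 °C
Reagents that add atoms: none
Why: Acidolysis of both 4-methoxybenzyl esters proceeds by SN1 cleavage at the benzylic C–O bond (cation trapped by anisole), which frees both acids without nucleophilic attack at the hindered C4 carboxyl and without base that could isomerise the trienoate or epimerise C4.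

**Compound list**

1 | hex-5-ynoic acid | C#CCCCC(=O)O | starting material
2 | trimethylsilyl 6-(trimethylsilyl)hex-5-ynoate | C[Si](C)(C)C#CCCCC(=O)O[Si](C)(C)C | intermediate (not isolated)
3 | 6-(trimethylsilyl)hex-5-ynoic acid | C[Si](C)(C)C#CCCCC(=O)O | intermediate
4 | tert-butyl(but-3-yn-1-yloxy)dimethylsilane | C#CCCO[Si](C)(C)C(C)(C)C | starting material
5 | [(1E)-4-{[tert-butyl(dimethyl)silyl]oxy}-2-methylbut-1-en-1-yl]dimethylalane | C[Al](C)/C=C(\C)CCO[Si](C)(C)C(C)(C)C | intermediate (not isolated)
6 | (2E)-5-{[tert-butyl(dimethyl)silyl]oxy}-3-methylpent-2-en-1-ol | C/C(CCO[Si](C)(C)C(C)(C)C)=C\CO | intermediate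
7 | (2E)-5-{[tert-butyl(dimethyl)silyl]oxy}-3-methylpent-2-en-1-yl 6-(trimethylsilyl)hex-5-ynoate | C[Si](C)(C)C#CCCCC(=O)OC/C=C(\C)CCO[Si](C)(C)C(C)(C)C | intermediate
8 | Z(O)-boron ketene acetal of 7 with the (4R,5R)-diazaborolidine (butynyl chain cis to O–B) | C[Si](C)(C)C#CCC/C=C(/OC/C=C(\C)CCO[Si](C)(C)C(C)(C)C)OB1N(S(=O)(=O)c2cc(C(F)(F)F)cc(C(F)(F)F)c2)[C@H](c2ccccc2)[C@@H](c2ccccc2)N1S(=O)(=O)c1cc(C(F)(F)F)cc(C(F)(F)F)c1 | intermediate (not isolated)
9 | B-acyloxy (4R,5R)-diazaborolidine of acid 10 | C[Si](C)(C)C#CCC[C@@H](C(=O)OB1N(S(=O)(=O)c2cc(C(F)(F)F)cc(C(F)(F)F)c2)[C@H](c2ccccc2)[C@@H](c2ccccc2)N1S(=O)(=O)c1cc(C(F)(F)F)cc(C(F)(F)F)c1)[C@](C)(C=C)CCO[Si](C)(C)C(C)(C)C | intermediate (not isolated)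
10 | (2R,3S)-3-(2-{[tert-butyl(dimethyl)silyl]oxy}ethyl)-3-methyl-2-[4-(trimethylsilyl)but-3-yn-1-yl]pent-4-enoic acid | C[Si](C)(C)C#CCC[C@@H](C(=O)O)[C@](C)(C=C)CCO[Si](C)(C)C(C)(C)C | intermediate
11 | 4-methoxybenzyl ester of 10 | C[Si](C)(C)C#CCC[C@@H](C(=O)OCc1ccc(OC)cc1)[C@](C)(C=C)CCO[Si](C)(C)C(C)(C)C | intermediate
12 | B-alkyl-9-borabicyclo[3.3.1]nonane from 11 (boron on the former vinyl terminus) | C[Si](C)(C)C#CCC[C@@H](C(=O)OCc1ccc(OC)cc1)[C@](C)(CCB1C2CCCC1CCC2)CCO[Si](C)(C)C(C)(C)C | intermediate (not isolated)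
13 | 4-methoxybenzyl (2R,3R)-3-(2-{[tert-butyl(dimethyl)silyl]oxy}ethyl)-5-hydroxy-3-methyl-2-[4-(trimethylsilyl)but-3-yn-1-yl]pentanoate | C[Si](C)(C)C#CCC[C@@H](C(=O)OCc1ccc(OC)cc1)[C@](C)(CCO)CCO[Si](C)(C)C(C)(C)C | intermediate
14 | 4-methoxybenzyl (2R,3S)-3-(2-{[tert-butyl(dimethyl)silyl]oxy}ethyl)-3-methyl-5-oxo-2-[4-(trimethylsilyl)but-3-yn-1-yl]pentanoate | C[Si](C)(C)C#CCC[C@@H](C(=O)OCc1ccc(OC)cc1)[C@](C)(CC=O)CCO[Si](C)(C)C(C)(C)C | intermediate
15 | 3-bromofuran | Brc1ccoc1 | starting material
16 | furan-3-yllithium | [Li]c1ccoc1 | intermediate (not isolated)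
17 | 4-methoxybenzyl (2R,3S)-3-(2-{[tert-butyl(dimethyl)silyl]oxy}ethyl)-5-(furan-3-yl)-5-hydroxy-3-methyl-2-[4-(trimethylsilyl)but-3-yn-1-yl]pentanoate, both C5 epimers | C[Si](C)(C)C#CCC[C@@H](C(=O)OCc1ccc(OC)cc1)[C@](C)(CC(O)c1ccoc1)CCO[Si](C)(C)C(C)(C)C | intermediate
18 | 4-methoxybenzyl (2R,3S)-3-(2-{[tert-butyl(dimethyl)silyl]oxy}ethyl)-5-(furan-3-yl)-3-methyl-5-oxo-2-[4-(trimethylsilyl)but-3-yn-1-yl]pentanoate | C[Si](C)(C)C#CCC[C@@H](C(=O)OCc1ccc(OC)cc1)[C@](C)(CC(=O)c1ccoc1)CCO[Si](C)(C)C(C)(C)C | intermediate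
19 | 4-methoxybenzyl (2R,3S)-5-(furan-3-yl)-3-(2-hydroxyethyl)-3-methyl-5-oxo-2-[4-(trimethylsilyl)but-3-yn-1-yl]pentanoate | C[Si](C)(C)C#CCC[C@@H](C(=O)OCc1ccc(OC)cc1)[C@](C)(CC(=O)c1ccoc1)CCO | intermediate
20 | 4-methoxybenzyl (2R,3S)-5-(furan-3-yl)-3-methyl-5-oxo-3-(2-oxoethyl)-2-[4-(trimethylsilyl)but-3-yn-1-yl]pentanoate | C[Si](C)(C)C#CCC[C@@H](C(=O)OCc1ccc(OC)cc1)[C@](C)(CC(=O)c1ccoc1)CC=O | intermediate
21 | erythro β-alkoxy allyl(diphenyl)phosphine adduct of 20, drawn as the lithium alkoxide (metal bound as a titanium isopropoxide ate complex; the two new centres are a mixture relative to the backbone and are left unspecified) | C[Si](C)(C)C#CCC[C@@H](C(=O)OCc1ccc(OC)cc1)[C@](C)(CC(=O)c1ccoc1)CC(O[Li])C(C=C)P(c1ccccc1)c1ccccc1 | intermediate (not isolated)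
22 | 4-methoxybenzyl (2R,3S,5Z)-3-[2-(furan-3-yl)-2-oxoethyl]-3-methyl-2-[4-(trimethylsilyl)but-3-yn-1-yl]octa-5,7-dienoate | C[Si](C)(C)C#CCC[C@@H](C(=O)OCc1ccc(OC)cc1)[C@](C)(CC(=O)c1ccoc1)C/C=C\C=C | intermediate
23 | caesium alkynoate from 22 | [Cs+].[O-]C(=O)C#CCC[C@@H](C(=O)OCc1ccc(OC)cc1)[C@](C)(CC(=O)c1ccoc1)C/C=C\C=C | intermediate (not isolated)
24 | bis(4-methoxybenzyl) (6R)-6-[(3S,5Z)-1-(furan-3-yl)-3-methyl-1-oxoocta-5,7-dien-3-yl]hept-2-ynedioate | COc1ccc(COC(=O)C#CCC[C@@H](C(=O)OCc2ccc(OC)cc2)[C@](C)(CC(=O)c2ccoc2)C/C=C\C=C)cc1 | intermediate (key-step precursor)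
25 | bis(4-methoxybenzyl) (2R)-2-[(3S,5Z)-1-(furan-3-yl)-3-methyl-1-oxoocta-5,7-dien-3-yl]-5,6-dimethylideneheptanedioate | C=C(CC[C@@H](C(=O)OCc1ccc(OC)cc1)[C@](C)(CC(=O)c1ccoc1)C/C=C\C=C)C(=C)C(=O)OCc1ccc(OC)cc1 | intermediate (not isolated)
26 | bis(4-methoxybenzyl) ester of the target, (4R,5S,7Z,9E) in overview locants | C=C1CC[C@@H](C(=O)OCc2ccc(OC)cc2)[C@](C)(CC(=O)c2ccoc2)C/C=C\C=C/1C(=O)OCc1ccc(OC)cc1 | intermediate (key-step product)
27 | (4R,5S,7Z,9E)-5-[2-(furan-3-yl)-2-oxoethyl]-5-methyl-1-methylidenecyclodeca-7,9-diene-4,10-dicarboxylic acid (overview locants) | C=C1CC[C@@H](C(=O)O)[C@](C)(CC(=O)c2ccoc2)C/C=C\C=C/1C(=O)O | target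

**Counts and risks**

Total step count: 15. Longest linear sequence: 14 steps (steps 2 to 15 from 4, or equally steps 1 and 3 to 15 from 1).

Steps most likely to fail:

1. Step 14 (Proposed new method). What may go wrong: closure in the exo mode to the nine-membered ring; arrest at tetraene 25 because the hindered acrylate-type methylene does not ring-close; oligomerisation; or catalyst attack at the internal C7=C8 bond with loss of butadiene. Fallback with known reactions, setting out from aldehyde 20 and returning at 26: Z-selective iodo-olefination of 20 with the ylide from [Ph3PCH2I]I and NaN(SiMe3)2 (THF/DMPU, −78 °C; Stork–Zhao olefination) would give the (Z)-vinyl iodide F1. Fluoride-mediated carboxylation and alkylation as in step 13 would give the iodo ynoate F2. Intermolecular cross enyne metathesis with ethylene (second-generation Grubbs catalyst, toluene, 80 °C), which has no ring strain to overcome, would give the iodo tetraene F3. An intramolecular Heck reaction (Pd(OAc)2, PPh3, Et3N, MeCN, high dilution, 70 °C) would then join C8 to the C9 methylene of the acrylate unit, and β-hydride elimination would form C9=C10 with C8 trans to the ester, which is 26.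

2. Step 4. What may go wrong: insufficient enantioface selection or a sluggish rearrangement at the quaternary centre, or attack of the Lewis acidic bromoborane on the silyl ether. Fallback, setting out from ester 7 and returning at 10: enolisation with LDA in THF/DMPU at −78 °C and trapping with Me3SiCl would give the Z(O)-trimethylsilyl ketene acetal F4, which on warming rearranges through the same chair to the racemic silyl ester F5. Hydrolysis would give the racemic acid, that is 10 together with its antipode F6, with the same relative configuration. Classical resolution through the crystalline 1-phenylethylammonium salt F7 (the amine antipode to be chosen by screening) and acidification would return 10.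

3. Step 13. What may go wrong: enolisation of the furyl ketone by fluoride, or base-induced isomerisation of the newly formed ynoate to an allenoate during the in-flask alkylation. Fallback, setting out from 22 and returning at 24: K2CO3 in MeOH would remove the silyl group to give the terminal alkyne F8. Silver-catalysed C–H carboxylation (AgI cat., Cs2CO3, CO2, DMF, 50 °C) with acidic work-up would give the free alkynoic acid F9. Esterification under neutral conditions with 4-methoxybenzyl 2,2,2-trichloroacetimidate in CH2Cl2 would give 24.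

**Further compounds**

F1 | step 14 | 4-methoxybenzyl (2R,3S,5Z)-3-[2-(furan-3-yl)-2-oxoethyl]-6-iodo-3-methyl-2-[4-(trimethylsilyl)but-3-yn-1-yl]hex-5-enoate | C[Si](C)(C)C#CCC[C@@H](C(=O)OCc1ccc(OC)cc1)[C@](C)(CC(=O)c1ccoc1)C/C=C\I
F2 | step 14 | bis(4-methoxybenzyl) ynoate analogue of 24 with a (Z)-3-iodoallyl arm in place of the pentadienyl arm | COc1ccc(COC(=O)C#CCC[C@@H](C(=O)OCc2ccc(OC)cc2)[C@](C)(CC(=O)c2ccoc2)C/C=C\I)cc1
F3 | step 14 | bis(4-methoxybenzyl) 5,6-dimethylideneheptanedioate analogue of 25 with the (Z)-3-iodoallyl arm | C=C(CC[C@@H](C(=O)OCc1ccc(OC)cc1)[C@](C)(CC(=O)c1ccoc1)C/C=C\I)C(=C)C(=O)OCc1ccc(OC)cc1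
F4 | step 4 | Z(O)-trimethylsilyl ketene acetal of 7 (butynyl chain cis to O–Si) | C[Si](C)(C)C#CCC/C=C(/OC/C=C(\C)CCO[Si](C)(C)C(C)(C)C)O[Si](C)(C)C
F5 | step 4 | trimethylsilyl ester of racemic 10 (one enantiomer drawn) | C[Si](C)(C)C#CCC[C@@H](C(=O)O[Si](C)(C)C)[C@](C)(C=C)CCO[Si](C)(C)C(C)(C)C
F6 | step 4 | (2S,3R)-antipode of 10 | C[Si](C)(C)C#CCC[C@H](C(=O)O)[C@@](C)(C=C)CCO[Si](C)(C)C(C)(C)C
F7 | step 4 | 1-phenylethylammonium salt of 10 (amine as a single enantiomer; the structure does not show its hand) | C[Si](C)(C)C#CCC[C@@H](C(=O)[O-])[C@](C)(C=C)CCO[Si](C)(C)C(C)(C)C.CC([NH3+])c1ccccc1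
F8 | step 13 | 4-methoxybenzyl (2R,3S,5Z)-2-(but-3-yn-1-yl)-3-[2-(furan-3-yl)-2-oxoethyl]-3-methylocta-5,7-dienoate | C#CCC[C@@H](C(=O)OCc1ccc(OC)cc1)[C@](C)(CC(=O)c1ccoc1)C/C=C\C=C
F9 | step 13 | (6R)-6-[(3S,5Z)-1-(furan-3-yl)-3-methyl-1-oxoocta-5,7-dien-3-yl]-7-[(4-methoxybenzyl)oxy]-7-oxohept-2-ynoic acid | OC(=O)C#CCC[C@@H](C(=O)OCc1ccc(OC)cc1)[C@](C)(CC(=O)c1ccoc1)C/C=C\C=C
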